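**Assumptions**
- 2',4'-Dihydroxy-6'-methoxyacetophenone (9) is commercially available (otherwise one acylation step from 3,5-dihydroxyanisole).
- The SMILES gives (S) at both the benzylic CH(Ar)₂ carbon and the carbinol carbon.
- The absolute sense of induction by the phosphoric acid in Step 6 cannot be predicted, so the catalyst antipode that gives the benzylic (S) centre is chosen by comparison with the natural product.
- Under the chiral-acid conditions, C-3' of the chalcone (flanked by two OH groups) is the preferred nucleophilic carbon over C-5'.

## Retrosynthetic overview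
1. Calyxin B ⇒ the benzylic C–C bond between chalcone C-3' and the diaryl-allyl carbon, made by an asymmetric dehydrative Friedel–Crafts (1,6-addition) of 4,2',4'-trihydroxy-6'-methoxychalcone onto an (E)-alkenyl p-quinone methide generated in situ from a 1-aryl-allylic diol. The carbinol of the diol is destroyed on ionisation, so it can be racemic.
2. The diol ⇒ cross-metathesis of (S)-1-(4-hydroxyphenyl)hex-5-en-3-ol with 1-(4-hydroxyphenyl)allyl alcohol.
3. The (S)-homoallylic alcohol ⇒ organocatalytic allylboration of 3-(4-hydroxyphenyl)propanal. This sets the first stereocentre.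
4. The chalcone ⇒ Claisen–Schmidt condensation of the acetophenone with 4-hydroxybenzaldehyde.
5. No rings are constructed; all three aryl rings come from the starting materials. Catalysts and generic reagents are not numbered.

## Route

**Step 1**
Reactants: 1, 3-(4-hydroxyphenyl)propan-1-ol
Product: 2, 3-(4-hydroxyphenyl)propanal
Conditions: SO₃·py (3 equiv), DMSO, Et₃N (5 equiv), CH₂Cl₂, 0 °C → rt, 2 h
Reagents that add atoms: none
Why: Parikh–Doering oxidation is mild and oxidises the primary alcohol selectively, leaving the free phenol untouched.

**Step 2**
Reactants: 2, 3-(4-hydroxyphenyl)propanal; 3, allylBpin (2-allyl-4,4,5,5-tetramethyl-1,3,2-dioxaborolane)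
Product: 4, (S)-1-(4-hydroxyphenyl)hex-5-en-3-ol
Conditions: (R)-TRIP (5 mol%), 3 Å MS, toluene, –30 °C, 48 h; then aq. NaHCO₃ workup
Reagents that add atoms: allylBpin, C=CCB1OC(C)(C)C(C)(C)O1 (supplies the allyl group)
Why: Chiral-phosphoric-acid-catalysed allylboration proceeds through a closed chair transition state in which the catalyst P–OH activates the pinacol oxygen and P=O orients the aldehyde. One aldehyde face is shielded, giving the (S)-carbinol (first stereocentre; the TRIP enantiomer is chosen to give S).

**Step 3**
Reactants: 5, 4-hydroxybenzaldehyde; 6, vinylmagnesium bromide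
Product: 7, (±)-1-(4-hydroxyphenyl)prop-2-en-1-ol
Conditions: 6 (3.0 equiv, 1 M in THF), THF, 0 °C → rt, 2 h; cold sat. NH₄Cl quench; used crude and immediately
Reagents that add atoms: vinylmagnesium bromide, C=C[Mg]Br (supplies the vinyl group)
Why: Grignard 1,2-addition to the aldehyde of the magnesium phenoxide; the carbinol configuration is irrelevant because this centre is lost by ionisation in Step 6.

**Step 4**
Reactants: 4, (S)-homoallylic alcohol (1 equiv); 7, vinyl carbinol (3 equiv)
Product: 8, (2E,5S)-1,7-bis(4-hydroxyphenyl)hept-2-ene-1,5-diol (C-1 epimeric mixture, about 1:1)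
Conditions: Hoveyda–Grubbs II (5 mol%), 1,4-benzoquinone (10 mol%), CH₂Cl₂ (0.05 M), 40 °C, 12 h, open to a vent
Reagents that add atoms: none (ethylene is lost)
Why: Cross-metathesis of a type I homoallylic alkene with an excess of the allylic alcohol partner gives the thermodynamic E-alkene. Benzoquinone suppresses Ru–H isomerisation. The unprotected 5-OH stereocentre is untouched.

**Step 5**
Reactants: 9, 2',4'-dihydroxy-6'-methoxyacetophenone; 5, 4-hydroxybenzaldehyde
Product: 10, (E)-1-(2,4-dihydroxy-6-methoxyphenyl)-3-(4-hydroxyphenyl)prop-2-en-1-one
Conditions: 50% aq. KOH (8 equiv), EtOH, rt → 50 °C, 24 h; then cold 1 M HCl to pH 3–4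
Reagents that add atoms: none (the aldehyde is reactant 5)
Why: Claisen–Schmidt aldol condensation of the phenolate-protected acetophenone enolate gives the E-chalcone, as in cardamonin-type syntheses.

**Step 6**
Reactants: 8, diol (1 equiv); 10, chalcone (2.5 equiv)
Product: 11, calyxin B
Conditions: (S)-STRIP, a SPINOL-derived phosphoric acid (10 mol%), CH₂Cl₂/toluene 1:1 (0.03 M), 3 Å MS, 30 °C, 48 h; neutral workup (no acid)
Reagents that add atoms: none (water is lost)
Why: Proposed new method: the chiral phosphoric acid ionises the p-hydroxyphenyl allylic alcohol by dehydration to an (E)-alkyl-alkenyl p-quinone methide, which stays ion-paired with the catalyst. The catalyst P–OH binds the quinone methide oxygen, and P=O binds the chalcone's free 4'-OH. C-3', flanked by two OH groups, attacks the benzylic (1,6) terminus of one diastereotopic face. Rearomatisation gives the (S)-diaryl allyl centre, with the E-alkene and the remote (S)-carbinol retained and no protecting groups needed. The closest known reaction is phosphoric-acid-catalysed 1,6-conjugate addition of arenes and phenols to p-quinone methides (dehydrative Friedel–Crafts of p-hydroxybenzhydrols). What is new is the alkyl-substituted dienyl quinone methide from a free diol, 1,6- over 1,8-selectivity, and a phloroglucinol-type chalcone as the C-nucleophile with C-3' over C-5' selectivity.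

**Checks**
- Target constitution: C₃₅H₃₄O₈. Step 6 sums C₁₉H₂₂O₄ (8) + C₁₆H₁₄O₅ (10) − H₂O = C₃₅H₃₄O₈.
- Every stereocentre is set once and not disturbed afterwards: the carbinol in Step 2, the benzylic centre in Step 6, and the E-alkene in Step 4. Step 6 is the last step.
- Functional-group survival: free phenols are tolerated in Steps 1–5. The acid-labile diaryl-allyl centre forms only in the final step and is worked up without acid.

## Compound list
1 | 3-(4-hydroxyphenyl)propan-1-ol | OCCCc1ccc(O)cc1 | starting material
2 | 3-(4-hydroxyphenyl)propanal | O=CCCc1ccc(O)cc1 | intermediate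
3 | allylBpin | C=CCB1OC(C)(C)C(C)(C)O1 | starting material
4 | (S)-1-(4-hydroxyphenyl)hex-5-en-3-ol | C=CC[C@@H](O)CCc1ccc(O)cc1 | intermediate
5 | 4-hydroxybenzaldehyde | O=Cc1ccc(O)cc1 | starting material
6 | vinylmagnesium bromide | C=C[Mg]Br | starting material
7 | (±)-1-(4-hydroxyphenyl)prop-2-en-1-ol | C=CC(O)c1ccc(O)cc1 | intermediate
8 | (2E,5S)-1,7-bis(4-hydroxyphenyl)hept-2-ene-1,5-diol (C-1 epimeric mixture) | Oc1ccc(cc1)C(O)/C=C/C[C@@H](O)CCc1ccc(O)cc1 | intermediate
9 | 2',4'-dihydroxy-6'-methoxyacetophenone | COc1cc(O)cc(O)c1C(C)=O | starting material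
10 | (E)-4,2',4'-trihydroxy-6'-methoxychalcone | COc1cc(O)cc(O)c1C(=O)/C=C/c1ccc(O)cc1 | intermediate
11 | calyxin B | COc1cc(O)c([C@@H](/C=C/C[C@@H](O)CCc2ccc(O)cc2)c2ccc(O)cc2)c(O)c1C(=O)/C=C/c1ccc(O)cc1 | target

## Summary
Total steps: 6. Longest linear sequence: 4 (Steps 1 → 2 → 4 → 6).

**Three steps most likely to fail**
1. **Step 6 (proposed new step):** the 1,6- versus 1,8-selectivity, the C-3' versus C-5' selectivity, or the dr may be poor. Fallback: couple 8 and 10 with an achiral Brønsted acid (e.g. 10 mol% diphenyl phosphate) to give the C-1 epimers, about 1:1. Separate the calyxin B diastereomer by preparative HPLC.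
2. **Step 4 (cross-metathesis with free phenols and an aryl allylic alcohol):** Ru decomposition or redox isomerisation may dominate. Fallback: change the disconnection. Cross-metathesise the bis-silylated 4 with acrolein to give the (E)-enal. Add 4-(silyloxy)phenylmagnesium bromide 1,2 to the enal, then remove the silyl groups with buffered TBAF to give 8.
3. **Step 2 (allylboration of an aliphatic aldehyde bearing a free phenol):** the ee may be eroded by phenol–boron exchange. Fallback: use the TBS-protected aldehyde in a stoichiometric Brown allylation with (+)-Ipc₂B(allyl), then remove TBS with buffered TBAF to give 4.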